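Atoms are numbered C1 (lactone C=O), C2, C3 (OAc), C4 (quaternary), C5 (lactone O–CH), C6 (CHMe), C7 (acyloxy CH), C8 (ring OCHMe). Everything rests on disconnecting the oxane ring between C6 and C7. An intramolecular Mukaiyama aldol of a (Z)-silyl enol ether of a C5 ethyl ketone onto a C7 α-alkoxy aldehyde closes the oxane and sets C6 and C7 in one operation. It exploits the quaternary C4 (enolisation only toward C6) and the all-equatorial C6-methyl, C7-oxygen and C8-methyl groups of the oxane ring. The precursor is an acyclic tertiary ether linking C4 through the ring oxygen to a lactaldehyde unit; the C5 ketone later becomes the lactone oxygen-bearing carbon.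

Key step: step 8

Remark: (−)-B-methoxydiisopinocampheylborane and acid 14 are taken as purchased reagents; the atom labels C1–C8 used below are those of the first paragraph.

Step 1
Reactants: 1 (E)-2-methylpent-2-enal
Product: 2 (3S,4S,5E)-3,5-dimethylocta-1,5-dien-4-ol
Conditions: trans-2-butene, KOt-Bu, n-BuLi, THF, −78 to −45 °C; (−)-Ipc2BOMe, −78 °C; BF3·OEt2; then 1, −78 °C; NaOH, H2O2, 0 °C to rt
Reagents that add atoms: trans-2-butene, C/C=C/C (delivered as the crotylborane made in the flask)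
Why: Brown crotylboration through a chair Zimmerman–Traxler transition state, in which the (E)-crotyl geometry should give the anti C2-methyl/C3-hydroxyl pair and the isopinocampheyl groups derived from (+)-α-pinene should direct addition to the Si face of the aldehyde, setting C2 and C3.

Step 2
Reactants: 2 (3S,4S,5E)-3,5-dimethylocta-1,5-dien-4-ol
Product: 3 (1S,2S)-1-[(2S,3S)-3-ethyl-2-methyloxiran-2-yl]-2-methylbut-3-en-1-ol
Conditions: VO(acac)2 (cat.), t-BuOOH, CH2Cl2, 0 °C to rt
Reagents that add atoms: tert-butyl hydroperoxide, CC(C)(C)OO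
Why: Hydroxyl-directed vanadium-catalysed epoxidation, in which A(1,2) strain between the C4 methyl and the carbinol substituent in the vanadate ester should give the erythro epoxy alcohol (C4 and C5), while the remote terminal vinyl group is not epoxidised.

Step 3
Reactants: 3 (1S,2S)-1-[(2S,3S)-3-ethyl-2-methyloxiran-2-yl]-2-methylbut-3-en-1-ol
Product: 4 tert-butyl{[(1S,2S)-1-[(2R,3S)-3-ethyl-2-methyloxiran-2-yl]-2-methylbut-3-en-1-yl]oxy}dimethylsilane
Conditions: TBSCl, imidazole, DMAP (cat.), DMF, 35 °C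
Reagents that add atoms: tert-butyldimethylsilyl chloride, CC(C)(C)[Si](C)(C)Cl
Why: Silylation of the hindered secondary alcohol (no new stereocentre) masks O3 with a group that cannot take part in the epoxide opening as an acyl group would.

Step 4
Reactants: 4 tert-butyl{[(1S,2S)-1-[(2R,3S)-3-ethyl-2-methyloxiran-2-yl]-2-methylbut-3-en-1-yl]oxy}dimethylsilane; 5 ethyl (S)-lactate
Product: 6 ethyl (2S)-2-{[(3S,4S,5S,6S)-5-(tert-butyldimethylsilyloxy)-3-hydroxy-4,6-dimethyloct-7-en-4-yl]oxy}propanoate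
Conditions: BF3·OEt2 (0.1 equiv), neat 5 (20 equiv), −20 to 0 °C; Et3N quench at 0 °C
Reagents that add atoms: none
Why: Lewis acid-catalysed alcoholysis of the trisubstituted epoxide at its tertiary carbon (borderline SN1/SN2) should occur with inversion and so set the quaternary C4 ether centre, while C8 is taken unchanged from the lactate.

Step 5
Reactants: 6 ethyl (2S)-2-{[(3S,4S,5S,6S)-5-(tert-butyldimethylsilyloxy)-3-hydroxy-4,6-dimethyloct-7-en-4-yl]oxy}propanoate
Product: 7 ethyl (2S)-2-{[(4R,5S,6S)-5-(tert-butyldimethylsilyloxy)-4,6-dimethyl-3-oxooct-7-en-4-yl]oxy}propanoate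
Conditions: Dess–Martin periodinane, NaHCO3, CH2Cl2, rt
Reagents that add atoms: none
Why: Dess–Martin oxidation of the secondary C5 alcohol gives the ethyl ketone needed as aldol donor; the buffered neutral conditions leave silyl ether, ester and the α-alkoxy stereocentres untouched.

Step 6
Reactants: 7 ethyl (2S)-2-{[(4R,5S,6S)-5-(tert-butyldimethylsilyloxy)-4,6-dimethyl-3-oxooct-7-en-4-yl]oxy}propanoate
Product: 8 ethyl (2S)-2-{[(2Z,4R,5S,6S)-3,5-bis(tert-butyldimethylsilyloxy)-4,6-dimethylocta-2,7-dien-4-yl]oxy}propanoate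
Conditions: TBSOTf, Et3N, CH2Cl2, 0 °C to rt
Reagents that add atoms: tert-butyldimethylsilyl triflate, CC(C)(C)[Si](C)(C)OS(=O)(=O)C(F)(F)F
Why: Soft enolisation and O-silylation of the ketone in preference to the ester; C4 is quaternary so only the ethyl side can enolise, and allylic strain against the quaternary C4 should favour the Z enol ether.

Step 7
Reactants: 8 ethyl (2S)-2-{[(2Z,4R,5S,6S)-3,5-bis(tert-butyldimethylsilyloxy)-4,6-dimethylocta-2,7-dien-4-yl]oxy}propanoate
Product: 9 (2S)-2-{[(2Z,4R,5S,6S)-3,5-bis(tert-butyldimethylsilyloxy)-4,6-dimethylocta-2,7-dien-4-yl]oxy}propanal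
Conditions: i-Bu2AlH (1.1 equiv), CH2Cl2, −78 °C; MeOH, aq. potassium sodium tartrate; used crude
Reagents that add atoms: none
Why: Partial reduction of the α-alkoxy ester: the tetrahedral aluminium hemiacetal is stable at −78 °C and gives the aldehyde only on work-up, while the ketone stays masked as the silyl enol ether and C8 is not touched.

Step 8
Reactants: 9 (2S)-2-{[(2Z,4R,5S,6S)-3,5-bis(tert-butyldimethylsilyloxy)-4,6-dimethylocta-2,7-dien-4-yl]oxy}propanal
Product: 10 (2R,4R,5R,6S)-2-[(1S,2S)-1-(tert-butyldimethylsilyloxy)-2-methylbut-3-en-1-yl]-5-hydroxy-2,4,6-trimethyloxan-3-one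
Conditions: BF3·OEt2 (1.2 equiv), CH2Cl2 (0.01 M), −78 to −40 °C; aq. NaHCO3
Reagents that add atoms: none
Why: BF3 activates the C7 aldehyde and the enol carbon C6 attacks it intramolecularly, the enol silyl group leaving as the fluorosilane and the boron aldolate giving the free ketol on work-up. The closest known reaction type is the intramolecular Mukaiyama aldol addition of a ketone silyl enol ether to an α-alkoxy aldehyde. The oxane ring closes in the 6-(enolendo)-exo-trig mode through a chair in which the C8 methyl and the bulky C4 side chain are equatorial and the C4 methyl is axial. C6 is controlled by the Z enol geometry (methyl anti to C4, hence equatorial) together with this chair, which fixes the enol face; C7 is controlled by the open antiperiplanar transition state in which the aldehyde oxygen lies anti to the ring ether oxygen (Cornforth arrangement, monodentate BF3, no chelation) and so becomes the equatorial hydroxyl. The step needs regioselective enolisation and facial selectivity at the aldehyde: the first is secured because C4 is quaternary, the second because the other chair would place the C8 methyl and the C4 side chain 1,3-diaxial and because BF3 cannot bridge the two oxygens.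

Step 9
Reactants: 10 (2R,4R,5R,6S)-2-[(1S,2S)-1-(tert-butyldimethylsilyloxy)-2-methylbut-3-en-1-yl]-5-hydroxy-2,4,6-trimethyloxan-3-one
Product: 11 (2S,3S,4R,5R,6S)-2-[(1S,2S)-1-(tert-butyldimethylsilyloxy)-2-methylbut-3-en-1-yl]-2,4,6-trimethyloxane-3,5-diol
Conditions: NaBH4, MeOH, −40 to 0 °C
Reagents that add atoms: none
Why: Borohydride reduction of the oxan-3-one by axial attack on the face opposite the axial C4 methyl should give the equatorial C5 alcohol, the later lactone oxygen.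

Step 10
Reactants: 11 (2S,3S,4R,5R,6S)-2-[(1S,2S)-1-(tert-butyldimethylsilyloxy)-2-methylbut-3-en-1-yl]-2,4,6-trimethyloxane-3,5-diol
Product: 13 (3R,4S,4aS,6S,7R,8R,8aS)-4-(tert-butyldimethylsilyloxy)-7-hydroxy-3,4a,6,8-tetramethylhexahydropyrano[3,2-b]pyran-2(3H)-one, via lactol 12 (not isolated)
Conditions: O3, CH2Cl2/MeOH, −78 °C; Me2S, −78 °C to rt; concentrate; then TEMPO (0.2 equiv), PhI(OAc)2, CH2Cl2, rt
Reagents that add atoms: ozone, [O-][O+]=O
Why: Ozonolysis of the only alkene gives the C1 aldehyde, which closes onto the C5 hydroxyl as the six-membered lactol; oxoammonium (TEMPO) oxidation should take the lactol to the trans-fused lactone faster than it oxidises the hindered secondary C7 hydroxyl, and no stereocentre is formed.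

Step 11
Reactants: 13 (3R,4S,4aS,6S,7R,8R,8aS)-4-(tert-butyldimethylsilyloxy)-7-hydroxy-3,4a,6,8-tetramethylhexahydropyrano[3,2-b]pyran-2(3H)-one; 14 2-[bis(2,2,2-trifluoroethoxy)phosphoryl]acetic acid
Product: 15 (3R,4S,4aS,6S,7R,8R,8aS)-4-(tert-butyldimethylsilyloxy)-3,4a,6,8-tetramethyl-2-oxooctahydropyrano[3,2-b]pyran-7-yl 2-[bis(2,2,2-trifluoroethoxy)phosphoryl]acetate
Conditions: DCC, DMAP (0.1 equiv), CH2Cl2, 0 °C to rt
Reagents that add atoms: none
Why: Carbodiimide (Steglich) esterification of the only free hydroxyl (C7) installs the olefination handle with retention at C7.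

Step 12
Reactants: 15 (3R,4S,4aS,6S,7R,8R,8aS)-4-(tert-butyldimethylsilyloxy)-3,4a,6,8-tetramethyl-2-oxooctahydropyrano[3,2-b]pyran-7-yl 2-[bis(2,2,2-trifluoroethoxy)phosphoryl]acetate
Product: 17 (3R,4S,4aS,6S,7R,8R,8aS)-4-(acetyloxy)-3,4a,6,8-tetramethyl-2-oxooctahydropyrano[3,2-b]pyran-7-yl 2-[bis(2,2,2-trifluoroethoxy)phosphoryl]acetate, via alcohol 16 (not isolated)
Conditions: 48% aq. HF, MeCN, 0 °C to rt; extractive work-up; then Ac2O, pyridine, DMAP (cat.), CH2Cl2, rt
Reagents that add atoms: acetic anhydride, CC(=O)OC(C)=O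
Why: Fluoride-mediated desilylation of O3 followed by DMAP-catalysed acetylation of the freed C3 hydroxyl; no stereocentre is touched, and the acetate is introduced only after all hydride and ozone steps.

Step 13
Reactants: 18 octane-1,2-diol
Product: 19 2-oxooctanal
Conditions: (COCl)2, DMSO, CH2Cl2, −78 °C; Et3N, −78 to 0 °C; used freshly prepared
Reagents that add atoms: none
Why: Swern oxidation of both hydroxyls of the 1,2-diol should give the α-ketoaldehyde without over-oxidation.

Step 14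
Reactants: 17 (3R,4S,4aS,6S,7R,8R,8aS)-4-(acetyloxy)-3,4a,6,8-tetramethyl-2-oxooctahydropyrano[3,2-b]pyran-7-yl 2-[bis(2,2,2-trifluoroethoxy)phosphoryl]acetate; 19 2-oxooctanal
Product: 20 botcinin J, (3R,4S,4aS,6S,7R,8R,8aS)-4-(acetyloxy)-3,4a,6,8-tetramethyl-2-oxooctahydropyrano[3,2-b]pyran-7-yl (2Z)-4-oxodec-2-enoate
Conditions: KN(SiMe3)2 (0.95 equiv), 18-crown-6, THF, −78 °C; then 19, −78 °C; aq. NH4Cl at −78 °C; work-up with exclusion of light
Reagents that add atoms: none
Why: Still–Gennari olefination: the trifluoroethyl phosphonate anion adds to the more electrophilic aldehyde carbonyl and the adduct eliminates under kinetic control, which should give the Z enoate; a slight deficit of base at −78 °C spares the lactone α-position and the C3 acetate.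

Compound list
1 | (E)-2-methylpent-2-enal | CC/C=C(\C)C=O | starting material
2 | (3S,4S,5E)-3,5-dimethylocta-1,5-dien-4-ol | C=C[C@H](C)[C@H](O)/C(C)=C/CC | intermediate
3 | (1S,2S)-1-[(2S,3S)-3-ethyl-2-methyloxiran-2-yl]-2-methylbut-3-en-1-ol | C=C[C@H](C)[C@H](O)[C@]1(C)O[C@H]1CC | intermediate
4 | tert-butyl{[(1S,2S)-1-[(2R,3S)-3-ethyl-2-methyloxiran-2-yl]-2-methylbut-3-en-1-yl]oxy}dimethylsilane | C=C[C@H](C)[C@H](O[Si](C)(C)C(C)(C)C)[C@]1(C)O[C@H]1CC | intermediate
5 | ethyl (S)-lactate | C[C@H](O)C(=O)OCC | starting material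
6 | ethyl (2S)-2-{[(3S,4S,5S,6S)-5-(tert-butyldimethylsilyloxy)-3-hydroxy-4,6-dimethyloct-7-en-4-yl]oxy}propanoate | C=C[C@H](C)[C@H](O[Si](C)(C)C(C)(C)C)[C@@](C)(O[C@@H](C)C(=O)OCC)[C@@H](O)CC | intermediate
7 | ethyl (2S)-2-{[(4R,5S,6S)-5-(tert-butyldimethylsilyloxy)-4,6-dimethyl-3-oxooct-7-en-4-yl]oxy}propanoate | C=C[C@H](C)[C@H](O[Si](C)(C)C(C)(C)C)[C@@](C)(O[C@@H](C)C(=O)OCC)C(=O)CC | intermediate
8 | ethyl (2S)-2-{[(2Z,4R,5S,6S)-3,5-bis(tert-butyldimethylsilyloxy)-4,6-dimethylocta-2,7-dien-4-yl]oxy}propanoate | C=C[C@H](C)[C@H](O[Si](C)(C)C(C)(C)C)[C@@](C)(O[C@@H](C)C(=O)OCC)/C(O[Si](C)(C)C(C)(C)C)=C/C | intermediate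
9 | (2S)-2-{[(2Z,4R,5S,6S)-3,5-bis(tert-butyldimethylsilyloxy)-4,6-dimethylocta-2,7-dien-4-yl]oxy}propanal | C=C[C@H](C)[C@H](O[Si](C)(C)C(C)(C)C)[C@@](C)(O[C@@H](C)C=O)/C(O[Si](C)(C)C(C)(C)C)=C/C | intermediate
10 | (2R,4R,5R,6S)-2-[(1S,2S)-1-(tert-butyldimethylsilyloxy)-2-methylbut-3-en-1-yl]-5-hydroxy-2,4,6-trimethyloxan-3-one | O[C@@H]1[C@@H](C)C(=O)[C@](C)(O[C@H]1C)[C@@H](O[Si](C)(C)C(C)(C)C)[C@@H](C)C=C | intermediate
11 | (2S,3S,4R,5R,6S)-2-[(1S,2S)-1-(tert-butyldimethylsilyloxy)-2-methylbut-3-en-1-yl]-2,4,6-trimethyloxane-3,5-diol | O[C@@H]1[C@@H](C)[C@H](O)[C@](C)(O[C@H]1C)[C@@H](O[Si](C)(C)C(C)(C)C)[C@@H](C)C=C | intermediate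
12 | lactol: (3R,4S,4aS,6S,7R,8R,8aS)-4-(tert-butyldimethylsilyloxy)-3,4a,6,8-tetramethyloctahydropyrano[3,2-b]pyran-2,7-diol, both C1 anomers | O[C@@H]1[C@@H](C)[C@@H]2OC(O)[C@H](C)[C@H](O[Si](C)(C)C(C)(C)C)[C@@]2(C)O[C@H]1C | intermediate
13 | (3R,4S,4aS,6S,7R,8R,8aS)-4-(tert-butyldimethylsilyloxy)-7-hydroxy-3,4a,6,8-tetramethylhexahydropyrano[3,2-b]pyran-2(3H)-one | O[C@@H]1[C@@H](C)[C@@H]2OC(=O)[C@H](C)[C@H](O[Si](C)(C)C(C)(C)C)[C@@]2(C)O[C@H]1C | intermediate
14 | 2-[bis(2,2,2-trifluoroethoxy)phosphoryl]acetic acid | OC(=O)CP(=O)(OCC(F)(F)F)OCC(F)(F)F | starting material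
15 | (3R,4S,4aS,6S,7R,8R,8aS)-4-(tert-butyldimethylsilyloxy)-3,4a,6,8-tetramethyl-2-oxooctahydropyrano[3,2-b]pyran-7-yl 2-[bis(2,2,2-trifluoroethoxy)phosphoryl]acetate | O=C(CP(=O)(OCC(F)(F)F)OCC(F)(F)F)O[C@@H]1[C@@H](C)[C@@H]2OC(=O)[C@H](C)[C@H](O[Si](C)(C)C(C)(C)C)[C@@]2(C)O[C@H]1C | intermediate
16 | (3R,4S,4aR,6S,7R,8R,8aS)-4-hydroxy-3,4a,6,8-tetramethyl-2-oxooctahydropyrano[3,2-b]pyran-7-yl 2-[bis(2,2,2-trifluoroethoxy)phosphoryl]acetate (same spatial arrangement as 15) | O=C(CP(=O)(OCC(F)(F)F)OCC(F)(F)F)O[C@@H]1[C@@H](C)[C@@H]2OC(=O)[C@H](C)[C@H](O)[C@@]2(C)O[C@H]1C | intermediate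
17 | (3R,4S,4aS,6S,7R,8R,8aS)-4-(acetyloxy)-3,4a,6,8-tetramethyl-2-oxooctahydropyrano[3,2-b]pyran-7-yl 2-[bis(2,2,2-trifluoroethoxy)phosphoryl]acetate | O=C(CP(=O)(OCC(F)(F)F)OCC(F)(F)F)O[C@@H]1[C@@H](C)[C@@H]2OC(=O)[C@H](C)[C@H](OC(C)=O)[C@@]2(C)O[C@H]1C | intermediate
18 | octane-1,2-diol | CCCCCCC(O)CO | starting material
19 | 2-oxooctanal | CCCCCCC(=O)C=O | intermediate
20 | botcinin J | CCCCCCC(=O)/C=C\C(=O)O[C@@H]1[C@@H](C)[C@@H]2OC(=O)[C@H](C)[C@H](OC(C)=O)[C@@]2(C)O[C@H]1C | target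

Total step count: 14. Longest linear sequence: 13 steps (steps 1 to 12 and step 14).

Steps most likely to fail

Step 4. The tertiary cation may undergo a 1,2-hydride-shift (semipinacol) rearrangement, or the secondary epoxide carbon may be attacked, faster than the weakly nucleophilic lactate captures C4. Fallback: the C4–O–C8 ether is formed by carbenoid O–H insertion instead of epoxide alcoholysis. Setting out from 4, aqueous HClO4 in THF should open the epoxide with water at the tertiary carbon with inversion to give (3S,4S,5S,6S)-5-(tert-butyldimethylsilyloxy)-4,6-dimethyloct-7-ene-3,4-diol F1. Dess–Martin oxidation of its secondary C5 hydroxyl should give the α-hydroxy ketone F2. Rh2(OAc)4-catalysed insertion of ethyl 2-diazopropanoate (slow addition) into the tertiary O–H bond should then give 7 together with its C8 epimer F3, which is to be removed by chromatography; the route is rejoined at 7.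

Step 8. Facial selectivity at the aldehyde may erode if a synclinal or chelated transition state competes with the antiperiplanar open one, giving the axial C7 alcohol. Fallback: C7 is set by a late SN2 inversion instead of in the ring closure. Setting out from 9, a chelating Lewis acid (MgBr2·OEt2 or TiCl4, CH2Cl2, −78 °C) should steer the same ring closure on purpose to the C7-epimeric ketol F4. Me4NBH(OAc)3, with hydride delivered from the axial C7 hydroxyl, should give the C7-epimeric diol F5 with the equatorial C5 hydroxyl. Ozonolysis and TEMPO/PhI(OAc)2 oxidation as in step 10 should give, through the C7-epimeric lactol F6, the C7-epimeric lactone F7. Mitsunobu esterification of F7 with acid 14 (PPh3, diisopropyl azodicarboxylate) should invert C7 and rejoin the route at 15.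

Step 14. The phosphonate anion may add to the hydrated or oligomerised ketoaldehyde or to its ketone carbonyl, and the Z enedione may isomerise to E under the basic conditions. Fallback: the olefination is run with a mono-carbonyl aldehyde and the ketone is installed afterwards under neutral conditions. Commercial non-1-en-3-ol is silylated (TBSCl, imidazole) to the silyl ether F8 and ozonised (O3; Me2S) to racemic 2-(tert-butyldimethylsilyloxy)octanal F9. Setting out from 17, Still–Gennari olefination with F9 should give the (Z)-4-silyloxy enoate F10 as both C4′ epimers. HF·pyridine should free the allylic alcohol F11, which is oxidised at once with Dess–Martin periodinane (NaHCO3 buffer) before it can lactonise, rejoining the route at 20.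

Further compounds
F1 | step 4 | (3S,4S,5S,6S)-5-(tert-butyldimethylsilyloxy)-4,6-dimethyloct-7-ene-3,4-diol | C=C[C@H](C)[C@H](O[Si](C)(C)C(C)(C)C)[C@@](C)(O)[C@@H](O)CC
F2 | step 4 | (4R,5S,6S)-5-(tert-butyldimethylsilyloxy)-4-hydroxy-4,6-dimethyloct-7-en-3-one | C=C[C@H](C)[C@H](O[Si](C)(C)C(C)(C)C)[C@@](C)(O)C(=O)CC
F3 | step 4 | C8 epimer of 7, ethyl (2R)-2-{[(4R,5S,6S)-5-(tert-butyldimethylsilyloxy)-4,6-dimethyl-3-oxooct-7-en-4-yl]oxy}propanoate | C=C[C@H](C)[C@H](O[Si](C)(C)C(C)(C)C)[C@@](C)(O[C@H](C)C(=O)OCC)C(=O)CC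
F4 | step 8 | C7 epimer of 10, (2R,4R,5S,6S)-2-[(1S,2S)-1-(tert-butyldimethylsilyloxy)-2-methylbut-3-en-1-yl]-5-hydroxy-2,4,6-trimethyloxan-3-one | O[C@H]1[C@@H](C)C(=O)[C@](C)(O[C@H]1C)[C@@H](O[Si](C)(C)C(C)(C)C)[C@@H](C)C=C
F5 | step 8 | C7 epimer of 11, (2S,3S,4R,5S,6S)-2-[(1S,2S)-1-(tert-butyldimethylsilyloxy)-2-methylbut-3-en-1-yl]-2,4,6-trimethyloxane-3,5-diol | O[C@H]1[C@@H](C)[C@H](O)[C@](C)(O[C@H]1C)[C@@H](O[Si](C)(C)C(C)(C)C)[C@@H](C)C=C
F6 | step 8 | C7 epimer of lactol 12 | O[C@H]1[C@@H](C)[C@@H]2OC(O)[C@H](C)[C@H](O[Si](C)(C)C(C)(C)C)[C@@]2(C)O[C@H]1C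
F7 | step 8 | C7 epimer of 13, (3R,4S,4aS,6S,7S,8R,8aS)-4-(tert-butyldimethylsilyloxy)-7-hydroxy-3,4a,6,8-tetramethylhexahydropyrano[3,2-b]pyran-2(3H)-one | O[C@H]1[C@@H](C)[C@@H]2OC(=O)[C@H](C)[C@H](O[Si](C)(C)C(C)(C)C)[C@@]2(C)O[C@H]1C
F8 | step 14 | tert-butyl(dimethyl)(non-1-en-3-yloxy)silane | C=CC(CCCCCC)O[Si](C)(C)C(C)(C)C
F9 | step 14 | 2-(tert-butyldimethylsilyloxy)octanal | CCCCCCC(O[Si](C)(C)C(C)(C)C)C=O
F10 | step 14 | (Z)-4-(tert-butyldimethylsilyloxy)dec-2-enoate of the core alcohol (C3 acetate), both C4′ epimers | CCCCCCC(O[Si](C)(C)C(C)(C)C)/C=C\C(=O)O[C@@H]1[C@@H](C)[C@@H]2OC(=O)[C@H](C)[C@H](OC(C)=O)[C@@]2(C)O[C@H]1C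
F11 | step 14 | (Z)-4-hydroxydec-2-enoate of the core alcohol (C3 acetate), both C4′ epimers | CCCCCCC(O)/C=C\C(=O)O[C@@H]1[C@@H](C)[C@@H]2OC(=O)[C@H](C)[C@H](OC(C)=O)[C@@]2(C)O[C@H]1C
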